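## Structural features

The target is a row of four rings: a 2-hydroxy-1,4-naphthoquinone (benzenoid ring A fused to the quinone ring), a resorcinol ring B and a 4-hydroxy-2-pyranone. C6 of ring A is joined to C1' of ring B through a ketone carbon, and C6' of ring B to C6'' of the pyranone through one methylene. There is no stereocentre, so the task is regiochemistry and the handling of five acidic hydroxyl groups. Ring A is fully differentiated (C5 methyl, C6 acyl, C7 hydroxyl, C8 hydrogen), and the quinone ring has oxygen at C1, C2 and C4 and hydrogen at C3, with the C2 hydroxyl on the C8a side. The fragile parts are the hydroxyquinone (reducible, open to nucleophiles), the hydroxypyranone (an oxidisable 1,3-dicarbonyl enol and a lactone), the doubly activated C6'–CH2–C6'' methylene and the ketone shielded by four ortho substituents. The real difficulty is to place the C2 oxygen relative to the unsymmetrical ring A, because oxidation of a preformed naphthalene or quinone cannot tell C2 from C3. The key step uses the sequence C4a–C4(O)–C3(H)–C2(O)–C1(O)–C8a: C4 is a carbene carbon on C4a, C1 a CO ligand, C2 and C3 an ynol ether, and the C5 methyl leaves C8a as the only site of ring closure.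

## Logic of the disconnections

32 to 30 (through 31): six O–alkyl bonds and the quinone oxidation level are traced back. All hydroxyls stay as ethers to the end and the quinone ring is stored as its 1,2,4-trialkoxy arene, in which C1, C2 and C4 already carry oxygen. The gain is that every intermediate is a neutral arene that tolerates bases and oxidants. The demand is a Lewis acid that cleaves six ethers without harming the pyranone, and an air oxidation of 31 that can give only one quinone.

30 to 28 (through 29): the lactone bond O1''–C2'' is cut. The pyranone becomes a masked acylketene, which removes the acidic ring from all earlier steps. The forward step must close the ring without base.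

28 to 27 to 24 plus 25 (through 26): the C5''–C6'' bond is cut at the carbinol level. This splits off the four-carbon unit as a commercial heterocycle. The forward step needs a carbon nucleophile that adds to an enolisable aldehyde beside an unprotected, hindered ketone.

24 to 23 to 22: changes of oxidation level and protection only. The side chain is carried as a silyl ether through the ring-forming steps.

22 to 18 plus 20 (through 21): ring B is cut at C1'–C2' and C5'–C6'. An ynone and a trioxygenated diene give the aromatic ring at the right oxidation level with both oxygens and the side chain in place. The forward step needs the nucleophilic diene terminus to attack the β-carbon of the ynone. 20 goes back to 19 by enolisation and silylation.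

18 to 17 to 14 plus 15 (through 16): the bond between the future ketone carbon and C1' is cut. This reduces the right half of the molecule to a commercial alkyne. The forward step is an acetylide addition to a doubly ortho-substituted aldehyde.

14 to 13 to 12 to 11: protecting-group and oxidation-level changes at C6 and at the C1 oxygen. The naphthol is capped so that the ring becomes a hydroquinone diether.

11 to 8 plus 9 (through 10): the quinone-ring bonds C3–C4, C1–C2 and C1–C8a are cut. One ring, three carbon–carbon bonds and all three oxygens are traced to a benzene derivative, a CO ligand and a two-carbon ynol ether. The forward step needs one sense of alkyne insertion and CO uptake before ring closure.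

8 to 4 plus 5 (through 6 and 7), then 4 to 3 to 2 to 1: the carbene carbon–aryl bond is cut, then the silyl ether, the alcohol and the bromine are removed in turn. The demand is a bromination para to the methoxy group.

## Other disconnections considered

Alternative 1: The cut is the lactone bond O1''–C2''. In the forward step 6-{3-[3,5-dimethoxy-2-(3,5,6,8-tetramethoxy-1-methyl-2-naphthoyl)phenyl]-2-oxopropyl}-2,2-dimethyl-4H-1,3-dioxin-4-one A2 would be heated in toluene. Loss of acetone would give an acylketene that the enol oxygen of the C6'' ketone captures, to give 6-[3,5-dimethoxy-2-(3,5,6,8-tetramethoxy-1-methyl-2-naphthoyl)benzyl]-4-hydroxy-2H-pyran-2-one A1.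
- In its favour: it is neutral, unimolecular, free of base and releases only acetone.
- Against it as the step that carries the strategy: it forms one C–O bond in the ring that is easiest to make, and A2 already contains every carbon of the target, so the naphthalene oxygenation and ring B remain unsolved.
- Comparison: A2 and A1 differ from 28 and 30 only in methoxy for ethoxy at one carbon, and the chosen plan uses this same closure as step 17. On structure and mechanism the two are therefore equal for this ring. On step economy the alternative adds nothing, because the C2 oxygen problem must still be solved elsewhere.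

Alternative 2: The cut goes through ring A at C4a–C5 and C8–C8a. In the forward step the diene 6-{2-[(2Z)-2-ethylidene-3-(tert-butyldimethylsilyloxy)but-3-enoyl]-3,5-dimethoxybenzyl}-4-methoxy-2H-pyran-2-one A5 would add to 2-bromo-5-methoxy-1,4-benzoquinone A4. Loss of HBr, enolisation and air oxidation would give 7-(tert-butyldimethylsilyloxy)-6-{2,4-dimethoxy-6-[(4-methoxy-2-oxo-2H-pyran-6-yl)methyl]benzoyl}-2-methoxy-5-methylnaphthalene-1,4-dione A3.
- In its favour: it is highly convergent, the quinone arrives at its final oxidation level, the bromine and the methoxy group of A4 steer the regiochemistry, and little remains after it. On convergence and on avoiding a late redox step it is better than the chosen plan.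
- Against it: A5 is a tetrasubstituted, cross-conjugated diene with an aroyl group on its central carbon. Its selective preparation beside an acidic pyranone methylene is uncertain, its s-cis conformer is crowded, and the adduct still needs elimination and dehydrogenation.
- Comparison: both plans fix the C2 oxygen by the polarity of a cycloaddition partner. The chosen plan puts its risk into a well-studied class of carbene benzannulation and pays with a long linear sequence. Alternative 2 would be shorter but puts all its risk into one fragile diene.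

Alternative 3: The cut is through ring B at C1'–C6' and C2'–C3'. In the forward step methyl 3-oxo-3-(3,5,6,8-tetramethoxy-1-methylnaphthalen-2-yl)propanoate A7 and (E)-6-(tert-butyldimethylsilyloxy)hex-3-en-2-one A8 would react with NaOMe. Michael addition and then Claisen closure would give racemic 5-[2-(tert-butyldimethylsilyloxy)ethyl]-3-hydroxy-4-(3,5,6,8-tetramethoxy-1-methyl-2-naphthoyl)cyclohex-3-en-1-one A6.
- In its favour: the reagents are cheap, the partner A8 is simple and acyclic, no heat-sensitive diene is needed, and two C–C bonds form in one operation. On reagent simplicity it is better than step 12.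
- Against it: A6 is one oxidation level below the resorcinol. It must be dehydrogenated beside a very electron-rich naphthalene, it is a triketone open to retro-Claisen cleavage by alkoxide, and its stereocentre is made only to be destroyed.
- Comparison: both build ring B with the same substitution pattern and the same number of C–C bonds. The cycloaddition of the chosen plan delivers the aromatic ring directly. Alternative 3 trades the alkynylation and oxidation steps for a keto ester synthesis and an aromatisation, so step economy is about equal. Like alternative 1 it leaves the quinone ring unaddressed.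

Key step: step 5

Remarks on the chemistry:
- The atom mapping of 8 and 11 onto the target was checked (carbene carbon to C4, CO to C1, ethoxy-bearing carbon to C2, C5 methyl beside C4a) and needed no correction.
- The substitution of 8 is kept: its silyl ether survives steps 4 to 6, and its aryl methoxy group ends ortho to the ketone, where Lewis acids cleave it readily.
- 9 is used as its commercial solution in hexanes.
- 17 and 27 are racemic and their carbinol centres are oxidised away.
- The hydroxyquinone and hydroxypyranone are written in the tautomeric forms of the target SMILES.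

## Steps

Step 1
Reactants: 1 2-methoxy-6-methylbenzoic acid
Product: 2 3-bromo-6-methoxy-2-methylbenzoic acid
Conditions: Br2 (1.05 equiv), AcOH, rt
Reagents that add atoms: bromine, BrBr
Why: Electrophilic aromatic bromination; of the two open activated positions the one para to the methoxy group (also ortho to methyl and meta to carboxyl) is the usual site for an anisole, and the carboxyl group tempers the ring so that one bromine enters.

Step 2
Reactants: 2 3-bromo-6-methoxy-2-methylbenzoic acid
Product: 3 (3-bromo-6-methoxy-2-methylphenyl)methanol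
Conditions: BH3·SMe2, THF, 0 °C to reflux; MeOH, H2O
Reagents that add atoms: none
Why: Borane reduction of a carboxylic acid through its acyloxyborane; the reagent leaves the aryl bromide and the ether alone and is small enough for a 2,6-disubstituted acid.

Step 3
Reactants: 3 (3-bromo-6-methoxy-2-methylphenyl)methanol
Product: 4 [(3-bromo-6-methoxy-2-methylbenzyl)oxy]triisopropylsilane
Conditions: i-Pr3SiCl, imidazole, DMF, rt
Reagents that add atoms: chlorotriisopropylsilane, CC(C)[Si](Cl)(C(C)C)C(C)C
Why: Silylation of a primary benzylic alcohol; the triisopropylsilyl ether must survive n-BuLi, the oxonium salt and NaH in steps 4 to 6 and still leave with fluoride in step 7.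

Step 4
Reactants: 4 [(3-bromo-6-methoxy-2-methylbenzyl)oxy]triisopropylsilane; 5 chromium hexacarbonyl Cr(CO)6
Product: 8 pentacarbonyl{methoxy[4-methoxy-2-methyl-3-(triisopropylsilyloxymethyl)phenyl]methylidene}chromium, via aryllithium 6 (not isolated), via lithium acylchromate 7 (not isolated)
Conditions: n-BuLi, THF, −78 °C; Cr(CO)6, −78 °C to rt; Me3OBF4, CH2Cl2/H2O, 0 °C
Reagents that add atoms: trimethyloxonium tetrafluoroborate, C[O+](C)C.F[B-](F)(F)F
Why: Fischer carbene synthesis: bromine–lithium exchange is faster than any deprotonation at −78 °C, aryllithium 6 adds to one CO ligand of 5 to give acylchromate 7, and the hard oxonium salt alkylates 7 on oxygen; the ortho methyl group slows the addition but does not prevent it.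

Step 5
Reactants: 8 pentacarbonyl{methoxy[4-methoxy-2-methyl-3-(triisopropylsilyloxymethyl)phenyl]methylidene}chromium; 9 ethoxyethyne
Product: 11 2-ethoxy-4,7-dimethoxy-5-methyl-6-(triisopropylsilyloxymethyl)naphthalen-1-ol, via tricarbonylchromium complex of the naphthol 10 (not isolated)
Conditions: 9 (3 equiv), degassed THF, 55 °C; then air, rt
Reagents that add atoms: none
Why: Dötz benzannulation of an aryl(alkoxy)carbene complex of zerovalent chromium with a terminal alkyne. Thermal loss of one cis CO opens a site for the ynol ether, which inserts into the Cr=C bond with its unsubstituted carbon on the carbene carbon (C3–C4), giving an η3-vinylcarbene whose carbene carbon now bears the ethoxy group. Migratory insertion of CO (C1–C2) gives an η4-vinylketene, and a 6π electrocyclisation onto the free ortho carbon of the aryl ring (C1–C8a, the six-membered ring closure) followed by enolisation gives the naphthol as its Cr(CO)3 complex 10, which air cleaves. The closest known reactions are benzannulations of aryl carbene complexes with terminal and heteroatom-substituted alkynes. No stereocentre is formed. The sense of insertion is secured by the size difference between H and OEt and by the nucleophilic β-carbon of the ynol ether, and the site of closure is secured because the other ortho position carries the methyl group. CO insertion into the donor-stabilised vinylcarbene is the slow event, so a donor solvent, a moderate temperature and an excess of 9 are chosen to favour the ketene over CO-free cyclisation; visible light, which drives CO insertion in alkoxycarbene complexes of chromium, can be applied if the vinylcarbene persists.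

Step 6
Reactants: 11 2-ethoxy-4,7-dimethoxy-5-methyl-6-(triisopropylsilyloxymethyl)naphthalen-1-ol
Product: 12 2-ethoxy-1,4,7-trimethoxy-5-methyl-6-(triisopropylsilyloxymethyl)naphthalene
Conditions: NaH, MeI, DMF, 0 °C, argon
Reagents that add atoms: iodomethane, CI
Why: Williamson methylation of the naphtholate, run under argon because 4-alkoxy-1-naphthols oxidise readily in air; it turns the new ring into a hydroquinone diether that tolerates organolithium reagents and mild oxidants.

Step 7
Reactants: 12 2-ethoxy-1,4,7-trimethoxy-5-methyl-6-(triisopropylsilyloxymethyl)naphthalene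
Product: 13 (6-ethoxy-3,5,8-trimethoxy-1-methylnaphthalen-2-yl)methanol
Conditions: Bu4NF, THF, rt
Reagents that add atoms: none
Why: Fluoride cleavage of the silyl ether; nothing else in 12 responds to fluoride.

Step 8
Reactants: 13 (6-ethoxy-3,5,8-trimethoxy-1-methylnaphthalen-2-yl)methanol
Product: 14 6-ethoxy-3,5,8-trimethoxy-1-methylnaphthalene-2-carbaldehyde
Conditions: Dess–Martin periodinane, CH2Cl2, rt
Reagents that add atoms: none
Why: Dess–Martin oxidation of a primary benzylic alcohol to the aldehyde; the reagent works on alcohols flanked by two ortho substituents and does not attack the electron-rich arene.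

Step 9
Reactants: 14 6-ethoxy-3,5,8-trimethoxy-1-methylnaphthalene-2-carbaldehyde; 15 tert-butyl(but-3-yn-1-yloxy)dimethylsilane
Product: 17 5-(tert-butyldimethylsilyloxy)-1-(6-ethoxy-3,5,8-trimethoxy-1-methylnaphthalen-2-yl)pent-2-yn-1-ol (racemic), via lithium acetylide 16 (not isolated)
Conditions: 15, n-BuLi, THF, −78 °C; then 14, −78 to 0 °C; H2O
Reagents that add atoms: none
Why: Addition of a lithium acetylide to an aldehyde; the slim nucleophile reaches the doubly ortho-substituted carbonyl, and the carbinol centre is formed racemic and removed in step 10.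

Step 10
Reactants: 17 5-(tert-butyldimethylsilyloxy)-1-(6-ethoxy-3,5,8-trimethoxy-1-methylnaphthalen-2-yl)pent-2-yn-1-ol
Product: 18 5-(tert-butyldimethylsilyloxy)-1-(6-ethoxy-3,5,8-trimethoxy-1-methylnaphthalen-2-yl)pent-2-yn-1-one
Conditions: MnO2, CH2Cl2, rt
Reagents that add atoms: none
Why: MnO2 oxidation of an alcohol that is both benzylic and propargylic, under neutral conditions that avoid isomerisation of the ynone through its γ-hydrogens.

Step 11
Reactants: 19 methyl (E)-3-methoxybut-2-enoate
Product: 20 1,3-dimethoxy-1-(trimethylsilyloxy)buta-1,3-diene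
Conditions: LiN(i-Pr)2, THF, −78 °C; Me3SiCl
Reagents that add atoms: chlorotrimethylsilane, C[Si](C)(C)Cl
Why: γ-Deprotonation of the vinylogous ester and O-silylation of the dienolate, the standard way to this Brassard-type diene; the geometry at the ketene acetal does not matter because that carbon becomes aromatic.

Step 12
Reactants: 18 5-(tert-butyldimethylsilyloxy)-1-(6-ethoxy-3,5,8-trimethoxy-1-methylnaphthalen-2-yl)pent-2-yn-1-one; 20 1,3-dimethoxy-1-(trimethylsilyloxy)buta-1,3-diene
Product: 22 {2-[2-(tert-butyldimethylsilyloxy)ethyl]-4,6-dimethoxyphenyl}(6-ethoxy-3,5,8-trimethoxy-1-methylnaphthalen-2-yl)methanone, via ortho-hydroxy ketone 21 (not isolated)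
Conditions: 20 (3 equiv), PhMe, 110 °C, sealed tube; then Cs2CO3, MeI, wet DMF, 40 °C
Reagents that add atoms: iodomethane, CI
Why: Diels–Alder reaction of an ynone with a 1,1,3-trioxygenated diene followed by aromatisation: the nucleophilic CH2 terminus of 20 bonds to the β-carbon of 18 and the ketene acetal carbon to the α-carbon, so loss of methanol and of the silyl group leaves phenol 21 with OH ortho and OMe para to the ketone and the side chain on C6'. Methylation in the same flask gives 22, and any ortho methyl ether formed by the other mode of elimination is the same compound.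

Step 13
Reactants: 22 {2-[2-(tert-butyldimethylsilyloxy)ethyl]-4,6-dimethoxyphenyl}(6-ethoxy-3,5,8-trimethoxy-1-methylnaphthalen-2-yl)methanone
Product: 23 (6-ethoxy-3,5,8-trimethoxy-1-methylnaphthalen-2-yl)[2-(2-hydroxyethyl)-4,6-dimethoxyphenyl]methanone
Conditions: Bu4NF, THF, 0 °C
Reagents that add atoms: none
Why: Fluoride cleavage of the primary silyl ether; the aryl ethers and the hindered ketone are unaffected.

Step 14
Reactants: 23 (6-ethoxy-3,5,8-trimethoxy-1-methylnaphthalen-2-yl)[2-(2-hydroxyethyl)-4,6-dimethoxyphenyl]methanone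
Product: 24 2-[2-(6-ethoxy-3,5,8-trimethoxy-1-methyl-2-naphthoyl)-3,5-dimethoxyphenyl]acetaldehyde
Conditions: Dess–Martin periodinane, CH2Cl2, 0 °C
Reagents that add atoms: none
Why: Dess–Martin oxidation of a 2-arylethanol to the arylacetaldehyde under near-neutral conditions that limit enolisation; 24 is used at once.

Step 15
Reactants: 24 2-[2-(6-ethoxy-3,5,8-trimethoxy-1-methyl-2-naphthoyl)-3,5-dimethoxyphenyl]acetaldehyde; 25 2,2,6-trimethyl-4H-1,3-dioxin-4-one
Product: 27 6-{3-[2-(6-ethoxy-3,5,8-trimethoxy-1-methyl-2-naphthoyl)-3,5-dimethoxyphenyl]-2-hydroxypropyl}-2,2-dimethyl-4H-1,3-dioxin-4-one (racemic), via lithium dienolate 26 (not isolated)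
Conditions: 25, LiN(i-Pr)2, THF, −78 °C; then 24, −78 °C; AcOH
Reagents that add atoms: none
Why: Vinylogous aldol addition: the lithium dienolate 26 reacts with aldehydes through its γ-carbon, and at −78 °C the aldehyde is attacked far faster than the shielded diaryl ketone; the carbinol centre is racemic and is oxidised in step 16.

Step 16
Reactants: 27 6-{3-[2-(6-ethoxy-3,5,8-trimethoxy-1-methyl-2-naphthoyl)-3,5-dimethoxyphenyl]-2-hydroxypropyl}-2,2-dimethyl-4H-1,3-dioxin-4-one
Product: 28 6-{3-[2-(6-ethoxy-3,5,8-trimethoxy-1-methyl-2-naphthoyl)-3,5-dimethoxyphenyl]-2-oxopropyl}-2,2-dimethyl-4H-1,3-dioxin-4-one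
Conditions: Dess–Martin periodinane (1.2 equiv), CH2Cl2, 0 °C to rt
Reagents that add atoms: none
Why: Dess–Martin oxidation of the secondary alcohol to the β-keto dioxinone; a small excess and a short reaction time avoid further oxidation at the activated methylene.

Step 17
Reactants: 28 6-{3-[2-(6-ethoxy-3,5,8-trimethoxy-1-methyl-2-naphthoyl)-3,5-dimethoxyphenyl]-2-oxopropyl}-2,2-dimethyl-4H-1,3-dioxin-4-one
Product: 30 6-[2-(6-ethoxy-3,5,8-trimethoxy-1-methyl-2-naphthoyl)-3,5-dimethoxybenzyl]-4-hydroxy-2H-pyran-2-one, via acylketene 29 (not isolated)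
Conditions: PhMe (0.01 M), 110 °C
Reagents that add atoms: none
Why: Thermal retro-[4+2] loss of acetone from the dioxinone gives acylketene 29, which the enol oxygen of the C6'' ketone captures in a six-membered closure through O1''–C2''; high dilution suppresses intermolecular trapping and no base is present.

Step 18
Reactants: 30 6-[2-(6-ethoxy-3,5,8-trimethoxy-1-methyl-2-naphthoyl)-3,5-dimethoxybenzyl]-4-hydroxy-2H-pyran-2-one
Product: 32 6-{2,4-dihydroxy-6-[(4-hydroxy-2-oxo-2H-pyran-6-yl)methyl]benzoyl}-2,7-dihydroxy-5-methylnaphthalene-1,4-dione (CNP0141484.0), via hydroxyhydroquinone 31 (not isolated)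
Conditions: BBr3 (15 equiv), CH2Cl2, −78 °C to rt; H2O; then air, EtOAc/pH 7 buffer
Reagents that add atoms: none
Why: Lewis-acid dealkylation of aryl ethers followed by autoxidation: BBr3 cleaves the five methyl ethers and the ethyl ether (those ortho to the ketone and the vicinal C1/C2 pair with chelation assistance), hydrolysis frees hydroxyhydroquinone 31, and 1,2,4-trihydroxynaphthalenes are oxidised by air to 2-hydroxy-1,4-naphthoquinones. Because C1, C2 and C4 already carry oxygen, only one quinone can result.

## Compound list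

1 | 2-methoxy-6-methylbenzoic acid | COc1cccc(C)c1C(=O)O | starting material
2 | 3-bromo-6-methoxy-2-methylbenzoic acid | COc1ccc(Br)c(C)c1C(=O)O | intermediate
3 | (3-bromo-6-methoxy-2-methylphenyl)methanol | COc1ccc(Br)c(C)c1CO | intermediate
4 | [(3-bromo-6-methoxy-2-methylbenzyl)oxy]triisopropylsilane | COc1ccc(Br)c(C)c1CO[Si](C(C)C)(C(C)C)C(C)C | intermediate
5 | chromium hexacarbonyl, Cr(CO)6 | O=C=[Cr](=C=O)(=C=O)(=C=O)(=C=O)=C=O | starting material
6 | [4-methoxy-2-methyl-3-(triisopropylsilyloxymethyl)phenyl]lithium | [Li]c1ccc(OC)c(CO[Si](C(C)C)(C(C)C)C(C)C)c1C | intermediate (not isolated)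
7 | lithium pentacarbonyl{[4-methoxy-2-methyl-3-(triisopropylsilyloxymethyl)phenyl](oxido)methylidene}chromate | [Li+].[O-]C(c1ccc(OC)c(CO[Si](C(C)C)(C(C)C)C(C)C)c1C)=[Cr](=C=O)(=C=O)(=C=O)(=C=O)=C=O | intermediate (not isolated)
8 | pentacarbonyl{methoxy[4-methoxy-2-methyl-3-(triisopropylsilyloxymethyl)phenyl]methylidene}chromium | COC(c1ccc(OC)c(CO[Si](C(C)C)(C(C)C)C(C)C)c1C)=[Cr](=C=O)(=C=O)(=C=O)(=C=O)=C=O | intermediate
9 | ethoxyethyne | C#COCC | starting material
10 | tricarbonyl[η6-2-ethoxy-4,7-dimethoxy-5-methyl-6-(triisopropylsilyloxymethyl)naphthalen-1-ol]chromium (written as arene plus Cr(CO)3 fragment) | Cc1c(CO[Si](C(C)C)(C(C)C)C(C)C)c(OC)cc2c1c(OC)cc(OCC)c2O.O=C=[Cr](=C=O)=C=O | intermediate (not isolated)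
11 | 2-ethoxy-4,7-dimethoxy-5-methyl-6-(triisopropylsilyloxymethyl)naphthalen-1-ol | Cc1c(CO[Si](C(C)C)(C(C)C)C(C)C)c(OC)cc2c1c(OC)cc(OCC)c2O | intermediate
12 | 2-ethoxy-1,4,7-trimethoxy-5-methyl-6-(triisopropylsilyloxymethyl)naphthalene | Cc1c(CO[Si](C(C)C)(C(C)C)C(C)C)c(OC)cc2c1c(OC)cc(OCC)c2OC | intermediate
13 | (6-ethoxy-3,5,8-trimethoxy-1-methylnaphthalen-2-yl)methanol | Cc1c(CO)c(OC)cc2c1c(OC)cc(OCC)c2OC | intermediate
14 | 6-ethoxy-3,5,8-trimethoxy-1-methylnaphthalene-2-carbaldehyde | Cc1c(C=O)c(OC)cc2c1c(OC)cc(OCC)c2OC | intermediate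
15 | tert-butyl(but-3-yn-1-yloxy)dimethylsilane | C#CCCO[Si](C)(C)C(C)(C)C | starting material
16 | [4-(tert-butyldimethylsilyloxy)but-1-yn-1-yl]lithium | [Li]C#CCCO[Si](C)(C)C(C)(C)C | intermediate (not isolated)
17 | 5-(tert-butyldimethylsilyloxy)-1-(6-ethoxy-3,5,8-trimethoxy-1-methylnaphthalen-2-yl)pent-2-yn-1-ol (racemic) | Cc1c(C(O)C#CCCO[Si](C)(C)C(C)(C)C)c(OC)cc2c1c(OC)cc(OCC)c2OC | intermediate
18 | 5-(tert-butyldimethylsilyloxy)-1-(6-ethoxy-3,5,8-trimethoxy-1-methylnaphthalen-2-yl)pent-2-yn-1-one | Cc1c(C(=O)C#CCCO[Si](C)(C)C(C)(C)C)c(OC)cc2c1c(OC)cc(OCC)c2OC | intermediate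
19 | methyl (E)-3-methoxybut-2-enoate | CO/C(C)=C/C(=O)OC | starting material
20 | 1,3-dimethoxy-1-(trimethylsilyloxy)buta-1,3-diene (ketene acetal geometry not defined) | COC(=C)C=C(OC)O[Si](C)(C)C | intermediate
21 | {2-[2-(tert-butyldimethylsilyloxy)ethyl]-6-hydroxy-4-methoxyphenyl}(6-ethoxy-3,5,8-trimethoxy-1-methylnaphthalen-2-yl)methanone | Cc1c(C(=O)c3c(O)cc(OC)cc3CCO[Si](C)(C)C(C)(C)C)c(OC)cc2c1c(OC)cc(OCC)c2OC | intermediate (not isolated)
22 | {2-[2-(tert-butyldimethylsilyloxy)ethyl]-4,6-dimethoxyphenyl}(6-ethoxy-3,5,8-trimethoxy-1-methylnaphthalen-2-yl)methanone | Cc1c(C(=O)c3c(OC)cc(OC)cc3CCO[Si](C)(C)C(C)(C)C)c(OC)cc2c1c(OC)cc(OCC)c2OC | intermediate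
23 | (6-ethoxy-3,5,8-trimethoxy-1-methylnaphthalen-2-yl)[2-(2-hydroxyethyl)-4,6-dimethoxyphenyl]methanone | Cc1c(C(=O)c3c(OC)cc(OC)cc3CCO)c(OC)cc2c1c(OC)cc(OCC)c2OC | intermediate
24 | 2-[2-(6-ethoxy-3,5,8-trimethoxy-1-methyl-2-naphthoyl)-3,5-dimethoxyphenyl]acetaldehyde | Cc1c(C(=O)c3c(OC)cc(OC)cc3CC=O)c(OC)cc2c1c(OC)cc(OCC)c2OC | intermediate
25 | 2,2,6-trimethyl-4H-1,3-dioxin-4-one | CC1=CC(=O)OC(C)(C)O1 | starting material
26 | lithium 2,2-dimethyl-6-methylidene-6H-1,3-dioxin-4-olate | [Li+].[O-]C1=CC(=C)OC(C)(C)O1 | intermediate (not isolated)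
27 | 6-{3-[2-(6-ethoxy-3,5,8-trimethoxy-1-methyl-2-naphthoyl)-3,5-dimethoxyphenyl]-2-hydroxypropyl}-2,2-dimethyl-4H-1,3-dioxin-4-one (racemic) | Cc1c(C(=O)c3c(OC)cc(OC)cc3CC(O)CC3=CC(=O)OC(C)(C)O3)c(OC)cc2c1c(OC)cc(OCC)c2OC | intermediate
28 | 6-{3-[2-(6-ethoxy-3,5,8-trimethoxy-1-methyl-2-naphthoyl)-3,5-dimethoxyphenyl]-2-oxopropyl}-2,2-dimethyl-4H-1,3-dioxin-4-one | Cc1c(C(=O)c3c(OC)cc(OC)cc3CC(=O)CC3=CC(=O)OC(C)(C)O3)c(OC)cc2c1c(OC)cc(OCC)c2OC | intermediate
29 | 6-[2-(6-ethoxy-3,5,8-trimethoxy-1-methyl-2-naphthoyl)-3,5-dimethoxyphenyl]-3,5-dioxohex-1-en-1-one | Cc1c(C(=O)c3c(OC)cc(OC)cc3CC(=O)CC(=O)C=C=O)c(OC)cc2c1c(OC)cc(OCC)c2OC | intermediate (not isolated)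
30 | 6-[2-(6-ethoxy-3,5,8-trimethoxy-1-methyl-2-naphthoyl)-3,5-dimethoxybenzyl]-4-hydroxy-2H-pyran-2-one | Cc1c(C(=O)c3c(OC)cc(OC)cc3Cc3cc(O)cc(=O)o3)c(OC)cc2c1c(OC)cc(OCC)c2OC | intermediate
31 | 6-[3,5-dihydroxy-2-(3,5,6,8-tetrahydroxy-1-methyl-2-naphthoyl)benzyl]-4-hydroxy-2H-pyran-2-one | Cc1c(C(=O)c3c(O)cc(O)cc3Cc3cc(O)cc(=O)o3)c(O)cc2c1c(O)cc(O)c2O | intermediate (not isolated)
32 | 6-{2,4-dihydroxy-6-[(4-hydroxy-2-oxo-2H-pyran-6-yl)methyl]benzoyl}-2,7-dihydroxy-5-methylnaphthalene-1,4-dione (CNP0141484.0) | Cc1c(C(=O)c2c(O)cc(O)cc2Cc2cc(O)cc(=O)o2)c(O)cc2c1C(=O)C=C(O)C2=O | target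

## Step count and least certain steps

Total: 18 steps. Longest linear sequence: 17 steps (1 to 32 through steps 1–10 and 12–18; step 11 is a one-step side branch).

Step 5 (key step). The most likely failure is stalling after alkyne insertion: the ethoxy-stabilised vinylcarbene inserts CO slowly, so ring closure without CO, uptake of a second alkyne or thermal decay of the ynol ether may outrun ketene formation. Fallback, from 8 and back at 12:
- Benzannulation of 8 with ethynyltrimethylsilane, an alkyne without a donor whose silyl group goes next to the CO-derived carbon for steric reasons, should give 4,7-dimethoxy-5-methyl-6-(triisopropylsilyloxymethyl)-2-(trimethylsilyl)naphthalen-1-ol F1.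
- Methylation (NaH, MeI) gives 1,4,7-trimethoxy-5-methyl-6-(triisopropylsilyloxymethyl)-2-(trimethylsilyl)naphthalene F2.
- Ipso-iododesilylation with ICl gives 2-iodo-1,4,7-trimethoxy-5-methyl-6-(triisopropylsilyloxymethyl)naphthalene F3.
- Ullmann-type etherification with ethanol (CuI, 1,10-phenanthroline, Cs2CO3) returns 12.
- The silicon marks C2, so the regiochemical relation is kept although the oxygen arrives later.

Step 12. The most likely failure is a slow cycloaddition at the β-alkylated, shielded ynone, so that the silyl ketene acetal diene decays before it reacts, or adds in a Michael sense without closing the ring. Fallback, from 14 and back at 22 (it replaces steps 9 to 12):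
- NBS bromination of commercial 2-(3,5-dimethoxyphenyl)ethanol ortho to the side chain gives 2-(2-bromo-3,5-dimethoxyphenyl)ethanol F4.
- Silylation gives [2-(2-bromo-3,5-dimethoxyphenyl)ethoxy](tert-butyl)dimethylsilane F5.
- Bromine–lithium exchange (n-BuLi, THF, −78 °C) and addition to 14 gives {2-[2-(tert-butyldimethylsilyloxy)ethyl]-4,6-dimethoxyphenyl}(6-ethoxy-3,5,8-trimethoxy-1-methylnaphthalen-2-yl)methanol F6 (racemic).
- Dess–Martin oxidation of F6 gives 22.

Step 15. The most likely failure is proton transfer from the enolisable arylacetaldehyde to the basic dienolate, followed by self-condensation, in place of addition. Fallback, from 24 and back at 27: 25 is converted (LiN(i-Pr)2, Me3SiCl) into trimethyl[(2,2-dimethyl-6-methylidene-6H-1,3-dioxin-4-yl)oxy]silane F7, which adds to 24 in a vinylogous Mukaiyama aldol reaction (BF3·OEt2, CH2Cl2, −78 °C). This non-basic, Lewis-acid path gives 27 after work-up.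

Step 18. The most likely failure is incomplete dealkylation, stalling at the ethyl ether or at the unactivated para methoxy group of ring B, or acid-induced condensation of the electron-rich polyphenol before it is oxidised. Fallback, from 30 and back at 32:
- Oxidative demethylation with (NH4)2Ce(NO3)6 (2.1 equiv, MeCN/H2O, 0 °C, slow addition) fixes the quinone first and gives 6-{2,4-dimethoxy-6-[(4-hydroxy-2-oxo-2H-pyran-6-yl)methyl]benzoyl}-2-ethoxy-7-methoxy-5-methylnaphthalene-1,4-dione F8.
- BBr3 at −78 to 0 °C then has only four ethers to cleave, all activated by a carbonyl group, and gives 32.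

## Further compounds

F1 | step 5 | 4,7-dimethoxy-5-methyl-6-(triisopropylsilyloxymethyl)-2-(trimethylsilyl)naphthalen-1-ol | Cc1c(CO[Si](C(C)C)(C(C)C)C(C)C)c(OC)cc2c1c(OC)cc([Si](C)(C)C)c2O
F2 | step 5 | 1,4,7-trimethoxy-5-methyl-6-(triisopropylsilyloxymethyl)-2-(trimethylsilyl)naphthalene | Cc1c(CO[Si](C(C)C)(C(C)C)C(C)C)c(OC)cc2c1c(OC)cc([Si](C)(C)C)c2OC
F3 | step 5 | 2-iodo-1,4,7-trimethoxy-5-methyl-6-(triisopropylsilyloxymethyl)naphthalene | Cc1c(CO[Si](C(C)C)(C(C)C)C(C)C)c(OC)cc2c1c(OC)cc(I)c2OC
F4 | step 12 | 2-(2-bromo-3,5-dimethoxyphenyl)ethanol | COc1cc(OC)c(Br)c(CCO)c1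
F5 | step 12 | [2-(2-bromo-3,5-dimethoxyphenyl)ethoxy](tert-butyl)dimethylsilane | COc1cc(OC)c(Br)c(CCO[Si](C)(C)C(C)(C)C)c1
F6 | step 12 | {2-[2-(tert-butyldimethylsilyloxy)ethyl]-4,6-dimethoxyphenyl}(6-ethoxy-3,5,8-trimethoxy-1-methylnaphthalen-2-yl)methanol (racemic) | Cc1c(C(O)c3c(OC)cc(OC)cc3CCO[Si](C)(C)C(C)(C)C)c(OC)cc2c1c(OC)cc(OCC)c2OC
F7 | step 15 | trimethyl[(2,2-dimethyl-6-methylidene-6H-1,3-dioxin-4-yl)oxy]silane | C=C1C=C(O[Si](C)(C)C)OC(C)(C)O1
F8 | step 18 | 6-{2,4-dimethoxy-6-[(4-hydroxy-2-oxo-2H-pyran-6-yl)methyl]benzoyl}-2-ethoxy-7-methoxy-5-methylnaphthalene-1,4-dione | Cc1c(C(=O)c3c(OC)cc(OC)cc3Cc3cc(O)cc(=O)o3)c(OC)cc2c1C(=O)C=C(OCC)C2=O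
A1 | alternative 1 | 6-[3,5-dimethoxy-2-(3,5,6,8-tetramethoxy-1-methyl-2-naphthoyl)benzyl]-4-hydroxy-2H-pyran-2-one | Cc1c(C(=O)c3c(OC)cc(OC)cc3Cc3cc(O)cc(=O)o3)c(OC)cc2c1c(OC)cc(OC)c2OC
A2 | alternative 1 | 6-{3-[3,5-dimethoxy-2-(3,5,6,8-tetramethoxy-1-methyl-2-naphthoyl)phenyl]-2-oxopropyl}-2,2-dimethyl-4H-1,3-dioxin-4-one | Cc1c(C(=O)c3c(OC)cc(OC)cc3CC(=O)CC3=CC(=O)OC(C)(C)O3)c(OC)cc2c1c(OC)cc(OC)c2OC
A3 | alternative 2 | 7-(tert-butyldimethylsilyloxy)-6-{2,4-dimethoxy-6-[(4-methoxy-2-oxo-2H-pyran-6-yl)methyl]benzoyl}-2-methoxy-5-methylnaphthalene-1,4-dione | Cc1c(C(=O)c3c(OC)cc(OC)cc3Cc3cc(OC)cc(=O)o3)c(O[Si](C)(C)C(C)(C)C)cc2c1C(=O)C=C(OC)C2=O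
A4 | alternative 2 | 2-bromo-5-methoxy-1,4-benzoquinone | COC1=CC(=O)C(Br)=CC1=O
A5 | alternative 2 | 6-{2-[(2Z)-2-ethylidene-3-(tert-butyldimethylsilyloxy)but-3-enoyl]-3,5-dimethoxybenzyl}-4-methoxy-2H-pyran-2-one | C/C=C(\C(=O)c1c(OC)cc(OC)cc1Cc1cc(OC)cc(=O)o1)C(=C)O[Si](C)(C)C(C)(C)C
A6 | alternative 3 | 5-[2-(tert-butyldimethylsilyloxy)ethyl]-3-hydroxy-4-(3,5,6,8-tetramethoxy-1-methyl-2-naphthoyl)cyclohex-3-en-1-one (racemic, one enantiomer drawn) | Cc1c(C(=O)C3=C(O)CC(=O)C[C@@H]3CCO[Si](C)(C)C(C)(C)C)c(OC)cc2c1c(OC)cc(OC)c2OC
A7 | alternative 3 | methyl 3-oxo-3-(3,5,6,8-tetramethoxy-1-methylnaphthalen-2-yl)propanoate | Cc1c(C(=O)CC(=O)OC)c(OC)cc2c1c(OC)cc(OC)c2OC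
A8 | alternative 3 | (E)-6-(tert-butyldimethylsilyloxy)hex-3-en-2-one | CC(=O)/C=C/CCO[Si](C)(C)C(C)(C)C
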